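The earlier runs and the new flask were generated by integration for an exercise; the scatter is artificial.

- Work with the fraction of substrate left: at a given time, in runs with the same charges of substrate, initiator and transfer agent, its logarithm divided by the equivalents of reagent stays close from run to run.

| setting | alder | cedar | ash | delta | zeta | eta |
|---|---|---|---|---|---|---|
| substrate | 20 mM | 20 mM | 20 mM | 20 mM | 20 mM | 20 mM |
| reagent | 1.3 equiv | 1.9 equiv | 2.9 equiv | 1.50 equiv | 2.00 equiv | 2.50 equiv |
| transfer agent | 6 mM | 6 mM | 6 mM | 6.00 mM | 6.00 mM | 6.00 mM |
| initiator | 1 mol% | 1 mol% | 1 mol% | 1 mol% | 1 mol% | 1 mol% |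
| remark | run made earlier | run made earlier | run made earlier |  |  |  |
| time |  |  |  | 20 min | 20 min | 20 min |

| run | time / min | substrate / % | target / % |
|---|---|---|---|
| alder | 0.833 | 98.5 | 0.4 |
| alder | 2.50 | 94.3 | 4.8 |
| alder | 5.00 | 90.3 | 7.0 |
| alder | 8.00 | 87.7 | 10.9 |
| alder | 10.0 | 84.9 | 8.8 |
| cedar | 0.833 | 97.4 | 1.1 |
| cedar | 2.50 | 92.0 | 4.0 |
| cedar | 5.00 | 86.9 | 8.9 |
| cedar | 8.00 | 81.7 | 13.8 |
| cedar | 10.0 | 77.5 | 16.3 |
| ash | 2.00 | 92.6 | 6.5 |
| ash | 4.00 | 84.2 | 13.0 |
| ash | 6.00 | 79.2 | 17.8 |
| ash | 8.00 | 72.4 | 20.6 |
| ash | 10.0 | 69.2 | 22.2 |

(standard deviation of a reading: 1 percentage point)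

- by-product is meant together with its idle adduct
- the earlier runs were read with a standard deviation of 1 percentage point
- candidate steps: initiator -> 2 initiating radical; substrate + initiating radical -> capped initiator + first chain carrier; reagent + first chain carrier -> target + second chain carrier; substrate + second chain carrier -> by-product + first chain carrier; transfer agent + first chain carrier -> side product + idle radical; 2 idle radical -> ended radicals; 2 second chain carrier -> ended chains; substrate + by-product <-> idle adduct
- what has gone from substrate into another species counts as reacted, even if it can come back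

* part of the substrate that has reacted at the end, delta
* part of the substrate that has reacted at the end, zeta
* part of the substrate that has reacted at the end, eta
* what raising the equivalents of reagent from its lowest to its highest value here does to the part of the substrate that has reacted (changes below 5 percentage points count as none) (it rises / no change / it falls)

- Take minus the natural logarithm of the fraction left at 10.0 min and divide it by the equivalents. You get 0.126 in alder, 0.134 in cedar and 0.127 in ash.
- The mean of these is the loss per equivalent, 0.129. Read it as the exponent of a pseudo-first-order decay of substrate.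
- Multiply by the equivalents for the exponent at 10.0 min: 0.194 in delta, 0.258 in zeta, 0.323 in eta.
- A straight line to 20 min multiplies the exponent by 2, which gives 32.1% reacted in delta.
- That factor is the weak link. Add the exponents of the three runs, using alder and cedar at 5.00 min and 10.0 min, and ash at 4.00 min and 8.00 min. The later sum is 1.79 times the earlier one, less than a straight line gives.
- Suppose the rate fades by a constant factor per minute. The excess over one is then the fade of the first span, and the next such factor is one plus its square: 1.62.
- Your commitment for 20 min is 27.0% reacted in delta, 34.2% in zeta and 40.8% in eta. That is a rise of 14 percentage points, more than 5 points.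
- The forecast says 28%, 36% and 43%, and it rises. It stretches the reacted part itself: “20 min gives about 1.5 to 1.6 times the 10 min conversion”. Its numbers stand above yours.
- The flasks give 26.8% in delta, 33.9% in zeta and 40.3% in eta. From the lowest to the highest equivalents of reagent, the answer on the part reacted is: it rises, by 14 points. So the forecast held.

    initiator → 2 initiating radical (k = 0.00113 s⁻¹)
    substrate + initiating radical → capped initiator + first chain carrier (k = 2.96 × 10⁵ M⁻¹ s⁻¹)
    reagent + first chain carrier → target + second chain carrier (k = 8200 M⁻¹ s⁻¹)
    substrate + second chain carrier → by-product + first chain carrier (k = 77000 M⁻¹ s⁻¹)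
    transfer agent + first chain carrier → side product + idle radical (kL = 2950 M⁻¹ s⁻¹)
    2 idle radical → ended radicals (k = 2.00 × 10⁷ M⁻¹ s⁻¹)
    2 second chain carrier → ended chains (k = 4.50 × 10⁸ M⁻¹ s⁻¹)
    substrate + by-product ⇌ idle adduct, settled at all times (K = 31.0 M⁻¹)

- At 20 min the exponent per equivalent is 0.208 in delta and 0.206 in eta, still steady across reagent. Now read delta at 50 min. Summing the same fading spans from the loss per equivalent gives an exponent of 0.465, so 37.2% reacted. That flask gives 34.0%, with 3.4% of its initiator left.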